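**Retrosynthetic overview**
1. The target (cembrane numbering) is a 14-membered carbocycle C1–C14 (ring B) bridged by a cis-2,5-tetrahydrofuran made of O, C1, C14, C13 and C12 (ring A). The endgame is C2≡C3 to (E)-C2=C3, C6 dithiane hydrolysis, then C11 formylation.
2. Ring B closes at C1–C2: the chain's own terminal acetylide opens a 2,7-dioxabicyclo[2.2.1]heptane ketal at C1. C5–C6 comes from a C6 dithiane anion and an (R)-alkynyl epoxide (C4 from (R)-2-methylglycidol). C8 comes from (S)-citronellol.
3. Key disconnection O–C12: the ring-A oxygen is traced back to the carbonyl oxygen of an acyclic C1 isopropyl ketone, and C11/C12 to the epoxide of an (E)-alkene. Epoxidation followed by isomerisation gives the bicyclic ketal in one operation.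
4. Enabling feature: the oxygen on C1 is 1,4-related to C12 through C14–C13. The C11 oxygen is vicinal to C12 and anti to the ring oxygen, and C2 and C11 sit cis on ring A. This is the imprint of a γ,δ-epoxy ketone opened 5-exo with inversion, whose C11 oxygen can hold C1 as a ketal and later hand its place to C2.
5. Ring order: ring A plus a temporary dioxolane (step 5), then ring B with loss of the dioxolane (step 14).

Key step: step 5

Remark: cembrane numbering is used throughout (C1 isopropyl-bearing ring carbon, C2=C3 alkene, C4 carbinol, C6 ketone, C8 methyl-bearing CH, C11 formyloxy CH, C12 methyl-bearing ether carbon, C13/C14 the CH2 groups of ring A). Commercial 1 and 13 are taken as single enantiomers.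

Step 1
Reactants: 1 (S)-citronellol
Product: 2 (S)-citronellol tert-butyldimethylsilyl ether
Conditions: TBSCl, imidazole, DMF, rt
Reagents that add atoms: tert-butyldimethylsilyl chloride, CC(C)(C)[Si](C)(C)Cl
Why: Imidazole-promoted silylation masks the future C6 oxygen through the oxidations and the enolate step, and leaves the C8 stereocentre brought in by 1 untouched.

Step 2
Reactants: 2 (S)-citronellol tert-butyldimethylsilyl ether
Product: 3 (2E,6S)-8-(tert-butyldimethylsilyloxy)-2,6-dimethyloct-2-en-1-ol
Conditions: SeO2 (0.2 equiv), t-BuOOH (2.5 equiv), CH2Cl2, 0 °C to rt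
Reagents that add atoms: tert-butyl hydroperoxide, CC(C)(C)OO (oxygen relayed through catalytic SeO2, O=[Se]=O)
Why: The Riley allylic oxidation (ene reaction, then [2,3]-shift) hydroxylates the methyl group trans to the chain of an isopropylidene unit, which fixes the (E)-geometry of C11=C12.

Step 3
Reactants: 3 (2E,6S)-8-(tert-butyldimethylsilyloxy)-2,6-dimethyloct-2-en-1-ol
Product: 4 (2E,6S)-1-bromo-8-(tert-butyldimethylsilyloxy)-2,6-dimethyloct-2-ene
Conditions: CBr4, PPh3, CH2Cl2, 0 °C
Reagents that add atoms: carbon tetrabromide, BrC(Br)(Br)Br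
Why: The Appel reaction replaces the primary allylic hydroxyl by SN2 on the alkoxyphosphonium salt, without allylic transposition or loss of alkene geometry.

Step 4
Reactants: 4 (2E,6S)-1-bromo-8-(tert-butyldimethylsilyloxy)-2,6-dimethyloct-2-ene, 5 3-methylbutan-2-one
Product: 7 (6E,10S)-12-(tert-butyldimethylsilyloxy)-2,6,10-trimethyldodec-6-en-3-one, via lithium enolate 6 (not isolated)
Conditions: 5 (3 equiv), LiN(iPr)2 (3 equiv), THF, −78 °C; then 4, DMPU, −78 to 0 °C
Reagents that add atoms: none
Why: Kinetic deprotonation at the methyl group, followed by ketone enolate alkylation with the reactive allylic bromide, forms C13–C14, and the excess of enolate suppresses double alkylation.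

Step 5
Reactants: 7 (6E,10S)-12-(tert-butyldimethylsilyloxy)-2,6,10-trimethyldodec-6-en-3-one
Product: 9 (1S,3R,4S)-3-[(3S)-5-(tert-butyldimethylsilyloxy)-3-methylpentyl]-1-isopropyl-4-methyl-2,7-dioxabicyclo[2.2.1]heptane, via epoxy ketone 8 (not isolated)
Conditions: 1,2:4,5-di-O-isopropylidene-β-D-erythro-hexo-2,3-diulo-2,6-pyranose (D-fructose-derived Shi ketone, 0.3 equiv), Oxone (2KHSO5·KHSO4·K2SO4), K2CO3, n-Bu4NHSO4 (cat.), Na2B4O7/Na2EDTA buffer, MeCN–CH2(OMe)2, 0 °C; extraction and drying; then BF3·OEt2 (0.1 equiv), CH2Cl2, −78 to −20 °C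
Reagents that add atoms: potassium peroxymonosulfate (active component of Oxone), [K+].[O-]S(=O)(=O)OO
Why: The dioxirane formed from the D-fructose-derived ketone and KHSO5 epoxidises the only alkene of 7 through the spiro transition state of the Shi epoxidation, which should give the (11R,12R)-epoxide 8 and so set C11 and the pre-inversion configuration of C12 under reagent control. With catalytic BF3·OEt2 the C1 carbonyl oxygen, held 1,4 to C12 by C14 and C13, opens the activated epoxide at its tertiary carbon from the rear (5-exo-tet, closes the tetrahydrofuran ring, C12 inverted to S), and the released C11 alkoxide collapses on the C1 oxocarbenium ion (6-exo-trig counted through C13 and C14), which closes the dioxolane ring of the bicycle. The closest known reaction type is the acid-catalysed isomerisation of γ,δ-epoxy ketones to 2,7-dioxabicyclo[2.2.1]heptanes. C1 has no freedom of its own, because the one-oxygen bridge from C11 can reach C1 only on the ring face that carries C11, so the ketal carbon forms in the single configuration dictated by C11 and C12, and this stored information later places C2 cis to C11. The step needs attack at C12 and not at C11 (6-endo attack would invert C11 and lead to the mirror-image core) and an SN2-like rather than free-cation opening, and both are secured because C12 is at once the exo position of a five-membered transition state and the carbon that best carries positive charge, with the internal nucleophile already in place at low temperature in a non-nucleophilic solvent. In one operation an acyclic ketone with one stereocentre becomes a bicycle with four, and the C1 ketone, the C11 hydroxyl and the C12 ether oxygen are masked for the carbanion chemistry that follows.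

Step 6
Reactants: 9 silyl-protected bicyclic ketal
Product: 10 (3S)-5-[(1S,3R,4S)-1-isopropyl-4-methyl-2,7-dioxabicyclo[2.2.1]heptan-3-yl]-3-methylpentan-1-ol
Conditions: n-Bu4NF, THF, rt
Reagents that add atoms: none
Why: Fluoride-induced desilylation frees the C6 hydroxyl under basic conditions to which the ketal is inert.

Step 7
Reactants: 10 ketal alcohol
Product: 11 (3S)-5-[(1S,3R,4S)-1-isopropyl-4-methyl-2,7-dioxabicyclo[2.2.1]heptan-3-yl]-3-methylpentanal
Conditions: n-Pr4N[RuO4] (5 mol %), NMO, 4 Å MS, CH2Cl2, rt
Reagents that add atoms: none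
Why: The Ley–Griffith oxidation runs neutral and anhydrous, so it should stop at the aldehyde and spare the acid-labile ketal, while C8 is β to the carbonyl and cannot epimerise.

Step 8
Reactants: 11 ketal aldehyde
Product: 12 2-{(2S)-4-[(1S,3R,4S)-1-isopropyl-4-methyl-2,7-dioxabicyclo[2.2.1]heptan-3-yl]-2-methylbutyl}-1,3-dithiane
Conditions: HS(CH2)3SH (1.05 equiv), Zn(OTf)2 (10 mol %), 4 Å MS, CH2Cl2, −20 to 0 °C
Reagents that add atoms: propane-1,3-dithiol, SCCCS
Why: In this mild Lewis-acid-catalysed dithioacetalisation the unhindered aldehyde should consume the single equivalent of dithiol far faster than the ketal carbon, which is shielded by isopropyl, can exchange.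

Step 9
Reactants: 13 (R)-2-methylglycidol
Product: 14 (S)-2-methyloxirane-2-carbaldehyde
Conditions: 2,2,6,6-tetramethylpiperidine-1-oxyl (TEMPO, 10 mol %), PhI(OAc)2, CH2Cl2, 0 °C to rt
Reagents that add atoms: none
Why: The oxoammonium (TEMPO) oxidation of the primary alcohol stops at the aldehyde, and the fully substituted C4 cannot epimerise.

Step 10
Reactants: 14 (S)-2-methyloxirane-2-carbaldehyde
Product: 15 (R)-2-ethynyl-2-methyloxirane
Conditions: MeC(O)C(N2)P(O)(OMe)2, K2CO3, MeOH, 0 °C to rt; product kept as an Et2O solution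
Reagents that add atoms: dimethyl (1-diazo-2-oxopropyl)phosphonate (Ohira–Bestmann reagent), CC(=O)C(=[N+]=[N-])P(=O)(OC)OC
Why: The Ohira–Bestmann (Seyferth–Gilbert) homologation turns the non-enolisable epoxy aldehyde into the terminal alkyne, adds C2, and breaks no bond at C4.

Step 11
Reactants: 15 (R)-2-ethynyl-2-methyloxirane
Product: 17 (R)-trimethyl[(2-methyloxiran-2-yl)ethynyl]silane, via lithium acetylide 16 (not isolated)
Conditions: n-BuLi, Et2O, −78 °C; Me3SiCl, −78 to 0 °C
Reagents that add atoms: chlorotrimethylsilane, C[Si](C)(C)Cl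
Why: Deprotonation and C-silylation block the acidic alkyne hydrogen, which would otherwise quench the dithiane anion of step 12, and make the fragment less volatile.

Step 12
Reactants: 12 ketal dithiane, 17 (R)-trimethyl[(2-methyloxiran-2-yl)ethynyl]silane
Product: 20 2-[(2S)-2-methyl-2-(triethylsilyloxy)-4-(trimethylsilyl)but-3-yn-1-yl]-2-{(2S)-4-[(1S,3R,4S)-1-isopropyl-4-methyl-2,7-dioxabicyclo[2.2.1]heptan-3-yl]-2-methylbutyl}-1,3-dithiane, via 2-lithiodithiane 18 (not isolated), via lithium alkoxide 19 (not isolated)
Conditions: 12, n-BuLi, THF, −30 °C; DMPU, 17, −30 to 0 °C; Et3SiCl, 0 °C to rt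
Reagents that add atoms: chlorotriethylsilane, CC[Si](Cl)(CC)CC
Why: In this Corey–Seebach umpolung the lithiated dithiane opens the 2,2-disubstituted epoxide by SN2 at its CH2 terminus (C5–C6 bond), so the C4–O bond and the configuration from 13 are untouched, the ketal shields C1, C11–O and C12–O from the carbanion, and the tertiary alkoxide is capped in the same flask.

Step 13
Reactants: 20 C-silylated seco compound
Product: 21 terminal alkyne (20 with C≡C–H in place of C≡C–SiMe3)
Conditions: K2CO3 (0.2 equiv), MeOH–THF, rt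
Reagents that add atoms: none
Why: Base-catalysed methanolysis of the C(sp)–Si bond is much faster than cleavage of a tertiary triethylsilyl ether, and it leaves ketal and dithiane alone.

Step 14
Reactants: 21 terminal alkyne
Product: 25 (1S,4S,8S,11R,12S)-1,12-epoxy-6,6-(propane-1,3-diyldisulfanediyl)-4-(triethylsilyloxy)cembr-2-yn-11-ol, via lithium acetylide 22 (not isolated), via alkynylalane 23 (not isolated), via aluminium alkoxide 24 (not isolated)
Conditions: n-BuLi (1.0 equiv), toluene, −78 to −20 °C; Me2AlCl (1.05 equiv), −20 °C; slow addition to toluene, 40 °C (final 1 mM); aqueous work-up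
Reagents that add atoms: none
Why: Proposed new method: the chain terminus becomes a dimethyl(alkynyl)alane, the only Lewis acid present, which should bind the less hindered ketal oxygen (the one on secondary C11), break the C1–O(C11) bond to a tetrahydrofuran oxocarbenium/aluminate ion pair, and pass its alkynyl ligand to C1 on the face the oxygen has just left, which is also the only face the C3–C10 tether can reach, so that C2 replaces oxygen with retention, C1 becomes S and the 14-membered ring closes; alkynyl migrates from aluminium far faster than methyl, high dilution favours the internal event, and the closest known reaction type is the retentive cleavage of acetals, bicyclic ketals and anhydro sugars by alkynyl- and hydrido-alanes, which has not been used to close a macrocycle or to build a quaternary centre next to an isopropyl group.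

Step 15
Reactants: 25 macrocyclic alkyne triethylsilyl ether
Product: 26 (1S,4S,8S,11R,12S)-1,12-epoxy-6,6-(propane-1,3-diyldisulfanediyl)cembr-2-yne-4,11-diol
Conditions: n-Bu4NF, THF, 0 °C to rt
Reagents that add atoms: none
Why: Fluoride desilylation frees the C4 hydroxyl, which is needed as the directing group for the alkyne reduction.

Step 16
Reactants: 26 macrocyclic alkynediol
Product: 28 (1S,2E,4S,8S,11R,12S)-1,12-epoxy-6,6-(propane-1,3-diyldisulfanediyl)cembr-2-ene-4,11-diol, via alkenylaluminate 27 (not isolated)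
Conditions: NaAlH2(OCH2CH2OMe)2 (4 equiv), THF, 0 °C to rt; aqueous work-up
Reagents that add atoms: none
Why: In this hydroxyl-directed trans-hydroalumination of a propargylic alcohol the C4 alkoxide binds aluminium, hydride goes to C3 and aluminium to C2 within a five-membered aluminate, and protonolysis should give only the (E)-alkene, while the dithiane keeps C6 out of reach of hydride.

Step 17
Reactants: 28 (E)-alkene diol dithiane
Product: 29 (1S,2E,4S,8S,11R,12S)-1,12-epoxy-4,11-dihydroxycembr-2-en-6-one
Conditions: MeI, CaCO3, MeCN–H2O (9:1), 40 °C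
Reagents that add atoms: water, O
Why: S-Alkylative dithiane hydrolysis buffered by CaCO3 stays close to neutral, which avoids both retro-aldol cleavage of the β-hydroxy ketone and ionisation of the tertiary allylic alcohol.

Step 18
Reactants: 29 keto diol
Product: 30 target, (1S,2E,4S,8S,11R,12S)-1,12-epoxy-11-formyloxy-4-hydroxycembr-2-en-6-one
Conditions: AcOCHO (prepared beforehand), pyridine, CH2Cl2, −20 to 0 °C
Reagents that add atoms: acetic formic anhydride, CC(=O)OC=O
Why: Acylation with the mixed anhydride transfers the smaller and more electrophilic formyl group to the secondary C11 hydroxyl, the tertiary C4 hydroxyl is too hindered to react at low temperature, and the most labile group of the target is installed last.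

**Compound list**
1 | (S)-citronellol, (3S)-3,7-dimethyloct-6-en-1-ol | OCC[C@@H](C)CCC=C(C)C | starting material
2 | (S)-citronellol tert-butyldimethylsilyl ether | CC(C)(C)[Si](C)(C)OCC[C@@H](C)CCC=C(C)C | intermediate
3 | (2E,6S)-8-(tert-butyldimethylsilyloxy)-2,6-dimethyloct-2-en-1-ol | CC(C)(C)[Si](C)(C)OCC[C@@H](C)CC/C=C(\C)CO | intermediate
4 | (2E,6S)-1-bromo-8-(tert-butyldimethylsilyloxy)-2,6-dimethyloct-2-ene | CC(C)(C)[Si](C)(C)OCC[C@@H](C)CC/C=C(\C)CBr | intermediate
5 | 3-methylbutan-2-one | CC(=O)C(C)C | starting material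
6 | lithium 3-methylbut-1-en-2-olate | [Li+].[O-]C(=C)C(C)C | intermediate
7 | (6E,10S)-12-(tert-butyldimethylsilyloxy)-2,6,10-trimethyldodec-6-en-3-one | CC(C)(C)[Si](C)(C)OCC[C@@H](C)CC/C=C(\C)CCC(=O)C(C)C | intermediate
8 | (6R,7R,10S)-12-(tert-butyldimethylsilyloxy)-6,7-epoxy-2,6,10-trimethyldodecan-3-one (11R,12R in cembrane numbering) | CC(C)(C)[Si](C)(C)OCC[C@@H](C)CC[C@H]1O[C@]1(C)CCC(=O)C(C)C | intermediate
9 | (1S,3R,4S)-3-[(3S)-5-(tert-butyldimethylsilyloxy)-3-methylpentyl]-1-isopropyl-4-methyl-2,7-dioxabicyclo[2.2.1]heptane | CC(C)(C)[Si](C)(C)OCC[C@@H](C)CC[C@H]1O[C@@]2(C(C)C)CC[C@]1(C)O2 | intermediate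
10 | (3S)-5-[(1S,3R,4S)-1-isopropyl-4-methyl-2,7-dioxabicyclo[2.2.1]heptan-3-yl]-3-methylpentan-1-ol | OCC[C@@H](C)CC[C@H]1O[C@@]2(C(C)C)CC[C@]1(C)O2 | intermediate
11 | (3S)-5-[(1S,3R,4S)-1-isopropyl-4-methyl-2,7-dioxabicyclo[2.2.1]heptan-3-yl]-3-methylpentanal | O=CC[C@@H](C)CC[C@H]1O[C@@]2(C(C)C)CC[C@]1(C)O2 | intermediate
12 | 2-{(2S)-4-[(1S,3R,4S)-1-isopropyl-4-methyl-2,7-dioxabicyclo[2.2.1]heptan-3-yl]-2-methylbutyl}-1,3-dithiane | S1CCCSC1C[C@@H](C)CC[C@H]2O[C@@]3(C(C)C)CC[C@]2(C)O3 | intermediate
13 | (R)-2-methylglycidol, [(2R)-2-methyloxiran-2-yl]methanol | OC[C@]1(C)CO1 | starting material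
14 | (S)-2-methyloxirane-2-carbaldehyde | O=C[C@]1(C)CO1 | intermediate
15 | (R)-2-ethynyl-2-methyloxirane | C#C[C@]1(C)CO1 | intermediate
16 | lithium acetylide of 15 | [Li]C#C[C@]1(C)CO1 | intermediate
17 | (R)-trimethyl[(2-methyloxiran-2-yl)ethynyl]silane | C[Si](C)(C)C#C[C@]1(C)CO1 | intermediate
18 | 2-lithio derivative of dithiane 12 | [Li]C1(SCCCS1)C[C@@H](C)CC[C@H]2O[C@@]3(C(C)C)CC[C@]2(C)O3 | intermediate
19 | lithium C4 alkoxide from 18 and 17 | C[Si](C)(C)C#C[C@@](C)(O[Li])CC1(SCCCS1)C[C@@H](C)CC[C@H]2O[C@@]3(C(C)C)CC[C@]2(C)O3 | intermediate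
20 | seco compound, C4 (S) triethylsilyl ether, C-trimethylsilyl alkyne, C6 dithiane, bicyclic ketal | C[Si](C)(C)C#C[C@@](C)(O[Si](CC)(CC)CC)CC1(SCCCS1)C[C@@H](C)CC[C@H]2O[C@@]3(C(C)C)CC[C@]2(C)O3 | intermediate
21 | seco compound with terminal alkyne | C#C[C@@](C)(O[Si](CC)(CC)CC)CC1(SCCCS1)C[C@@H](C)CC[C@H]2O[C@@]3(C(C)C)CC[C@]2(C)O3 | intermediate
22 | lithium acetylide of 21 | [Li]C#C[C@@](C)(O[Si](CC)(CC)CC)CC1(SCCCS1)C[C@@H](C)CC[C@H]2O[C@@]3(C(C)C)CC[C@]2(C)O3 | intermediate
23 | dimethyl(alkynyl)alane of 21 | C[Al](C)C#C[C@@](C)(O[Si](CC)(CC)CC)CC1(SCCCS1)C[C@@H](C)CC[C@H]2O[C@@]3(C(C)C)CC[C@]2(C)O3 | intermediate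
24 | dimethylaluminium C11 alkoxide of 25 | CC(C)[C@]12C#C[C@@](C)(O[Si](CC)(CC)CC)CC3(SCCCS3)C[C@@H](C)CC[C@@H](O[Al](C)C)[C@](C)(CC1)O2 | intermediate
25 | (1S,4S,8S,11R,12S)-1,12-epoxy-6,6-(propane-1,3-diyldisulfanediyl)-4-(triethylsilyloxy)cembr-2-yn-11-ol | CC(C)[C@]12C#C[C@@](C)(O[Si](CC)(CC)CC)CC3(SCCCS3)C[C@@H](C)CC[C@@H](O)[C@](C)(CC1)O2 | intermediate
26 | (1S,4S,8S,11R,12S)-1,12-epoxy-6,6-(propane-1,3-diyldisulfanediyl)cembr-2-yne-4,11-diol | CC(C)[C@]12C#C[C@@](C)(O)CC3(SCCCS3)C[C@@H](C)CC[C@@H](O)[C@](C)(CC1)O2 | intermediate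
27 | disodium bis-aluminate: five-membered C2–Al–O–C4 alkenylaluminate, C11 alkoxy(hydrido)aluminate | CC(C)[C@]12/C3=C/[C@@](C)(O[Al-]3(OCCOC)OCCOC)CC4(SCCCS4)C[C@@H](C)CC[C@@H](O[AlH-](OCCOC)OCCOC)[C@](C)(CC1)O2.[Na+].[Na+] | intermediate
28 | (1S,2E,4S,8S,11R,12S)-1,12-epoxy-6,6-(propane-1,3-diyldisulfanediyl)cembr-2-ene-4,11-diol | CC(C)[C@]12/C=C/[C@@](C)(O)CC3(SCCCS3)C[C@@H](C)CC[C@@H](O)[C@](C)(CC1)O2 | intermediate
29 | (1S,2E,4S,8S,11R,12S)-1,12-epoxy-4,11-dihydroxycembr-2-en-6-one | CC(C)[C@]12/C=C/[C@@](C)(O)CC(=O)C[C@@H](C)CC[C@@H](O)[C@](C)(CC1)O2 | intermediate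
30 | (1S,2E,4S,8S,11R,12S)-1,12-epoxy-11-formyloxy-4-hydroxycembr-2-en-6-one | CC(C)[C@]12/C=C/[C@@](C)(O)CC(=O)C[C@@H](C)CC[C@@H](OC=O)[C@](C)(CC1)O2 | target

**Count**
Total steps: 18. Longest linear sequence: 15 (steps 1–8 and 12–18).

**Steps most likely to fail**

1. Step 14. Ring closure may lose against intermolecular ketal opening (oligomerisation), against methyl transfer from aluminium, or against cleavage of the other ketal C–O bond.
 - The fallback sets out from 12 and 15 and comes back at 26. It forms C1–C2 between two molecules and closes the ring at C5–C6 instead.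
 - Epoxide 15 is opened at its CH2 terminus with LiBr/AcOH to (R)-1-bromo-2-methylbut-3-yn-2-ol F1, which is silylated (Et3SiOTf, 2,6-lutidine) to its triethylsilyl ether F2.
 - The dimethylalane of F2 (n-BuLi, then Me2AlCl), used in excess in toluene, opens ketal 12 by the established intermolecular organoalane cleavage of bicyclic ketals with retention. This gives the alkynyl tetrahydrofuran bromide F3.
 - n-Bu4NF removes the silyl group, and the tertiary alkoxide displaces the neighbouring bromide to give the epoxide F4.
 - Double deprotonation (n-BuLi, THF–DMPU, C11 alkoxide and dithiane anion) and warming at high dilution closes the 14-membered ring by attack of the sulfur-stabilised carbanion on the epoxide CH2. This is the classical carbanion/epoxide macrocyclisation of cembranoid chemistry, and it delivers 26 directly.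

2. Step 16. The alkenylaluminate carries aluminium on C2, next to the C1–O bond, so β-elimination with opening of ring A towards an allene may compete. Hydroalumination of an alkyne between two fully substituted carbons may also be slow.
 - The fallback sets out from 26 and comes back at 29.
 - The dithiane is hydrolysed first (MeI, CaCO3, aqueous MeCN) to the alkynyl keto diol F5.
 - Hydroxyl-directed ruthenium-catalysed trans-hydrostannation ([Cp*RuCl]4, Bu3SnH, CH2Cl2) places tin on C3, beside the free C4 hydroxyl and away from the ring oxygen. This gives the alkenylstannane F6.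
 - Protodestannation with Ph2P(O)OH proceeds with retention and gives the (E)-alkene 29.

3. Step 5. Facial selectivity of oxygen transfer to the flexible alkene may be incomplete. Part of the epoxide may also open through a free C12 cation, with loss of inversion or a 1,2-hydride shift.
 - The fallback sets out from 3 and comes back at 8. It sets C11/C12 by hydroxyl-directed catalysis before the C13–C14 bond is made.
 - Sharpless asymmetric epoxidation of allylic alcohol 3 (Ti(OiPr)4, D-(−)-diethyl tartrate, t-BuOOH, 4 Å MS) gives the (2R,3R)-epoxy alcohol F7.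
 - Iodination (I2, PPh3, imidazole) gives the epoxy iodide F8, and alkylation with lithium enolate 6 gives epoxy ketone 8. Compound 8 is now isolated and purified before it is isomerised to 9 with the Lewis acid.

**Further compounds**
F1 | step 14 | (R)-1-bromo-2-methylbut-3-yn-2-ol | C#C[C@@](C)(O)CBr
F2 | step 14 | triethylsilyl ether of F1 | C#C[C@@](C)(O[Si](CC)(CC)CC)CBr
F3 | step 14 | cis-2,5-tetrahydrofuran with C1 isopropyl and C1 alkynyl arm (C4 triethylsilyl ether, C5 bromide), free C11 hydroxyl, 2-H dithiane at C6 | CC(C)[C@]1(C#C[C@@](C)(O[Si](CC)(CC)CC)CBr)CC[C@](C)(O1)[C@H](O)CC[C@H](C)CC2SCCCS2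
F4 | step 14 | C4–C5 epoxide derived from F3 | CC(C)[C@]1(C#C[C@]2(C)CO2)CC[C@](C)(O1)[C@H](O)CC[C@H](C)CC3SCCCS3
F5 | step 16 | (1S,4S,8S,11R,12S)-1,12-epoxy-4,11-dihydroxycembr-2-yn-6-one | CC(C)[C@]12C#C[C@@](C)(O)CC(=O)C[C@@H](C)CC[C@@H](O)[C@](C)(CC1)O2
F6 | step 16 | 3-(tributylstannyl) derivative of 29, C1 and C4 trans on the alkene | CC(C)[C@]12/C=C([Sn](CCCC)(CCCC)CCCC)/[C@@](C)(O)CC(=O)C[C@@H](C)CC[C@@H](O)[C@](C)(CC1)O2
F7 | step 5 | {(2R,3R)-3-[(3S)-5-(tert-butyldimethylsilyloxy)-3-methylpentyl]-2-methyloxiran-2-yl}methanol | CC(C)(C)[Si](C)(C)OCC[C@@H](C)CC[C@H]1O[C@]1(C)CO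
F8 | step 5 | epoxy iodide derived from F7 | CC(C)(C)[Si](C)(C)OCC[C@@H](C)CC[C@H]1O[C@]1(C)CI
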